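**Plan**

- Feature used: the C6 side chain C(=O)–CH2–CH(OH)–Ph is what a 3-aryl-5-phenyl-4,5-dihydroisoxazole gives on N–O cleavage and imine hydrolysis (C3 = ketone carbon, C4 = CH2, ring oxygen on C5 = carbinol oxygen). C6 lies between the C5 oxygen and the C7 methoxy group, so the derived nitrile oxide is shielded on both sides and can be handled as a discrete compound.
- Retrosynthetic cuts, in order: the phenol O–Si bond; the ketone back to the C=N–O unit; the C3–C4 and O1–C5 bonds of the isoxazoline (aryl nitrile oxide plus styrene); the nitrile oxide back to the aldehyde through its oxime; the pyran C4–C4a and O1–C2 bonds (a 2,4-dihydroxybenzaldehyde plus an enal).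
- Forward: the pyran ring is fused onto the benzaldehyde first, the isoxazoline ring is then closed by [3+2] cycloaddition and opened again at N–O, and the phenol is set free last.
- Stereochemistry: the only stereocentre (benzylic C–O) arises in the cycloaddition as a racemate. The (S)-enantiomer is separated on a chiral stationary phase directly afterwards and is carried through unchanged, because none of its four bonds is broken later.

Key step: step 5

Assumption: 2,4-dihydroxy-6-methoxybenzaldehyde is taken as a purchasable starting material (it is also the formylation product of 5-methoxyresorcinol).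
Assumption: the elution order in step 6 cannot be predicted, so the (S)-assignment of the collected enantiomer is taken to be confirmed independently (anomalous-dispersion X-ray analysis or chiroptical comparison of 13 with the natural product).

**Step 1**
Reactants: 1 2,4-dihydroxy-6-methoxybenzaldehyde; 2 3-methylbut-2-enal
Product: 4 5-hydroxy-7-methoxy-2,2-dimethyl-2H-chromene-6-carbaldehyde, via quinone methide 3 (not isolated)
Conditions: excess enal, ethylenediammonium diacetate (cat.), xylene, 140 °C
Reagents that add atoms: none
Why: Amine-salt-catalysed Knoevenagel-type condensation at C3 should give quinone methide 3, which closes by oxa-6π-electrocyclisation through the non-chelated 4-oxygen; attack at C3 and not at C5 is expected because C3 lies ortho to both free phenol oxygens, as in the well-known annulation of 2,4-dihydroxybenzaldehyde.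

**Step 2**
Reactants: 4 5-hydroxy-7-methoxy-2,2-dimethyl-2H-chromene-6-carbaldehyde
Product: 5 5-[(tert-butyldimethylsilyl)oxy]-7-methoxy-2,2-dimethyl-2H-chromene-6-carbaldehyde
Conditions: TBSCl (1.5 equiv), imidazole (3 equiv), DMF, 25 °C
Reagents that add atoms: tert-butyldimethylsilyl chloride (TBSCl), CC(C)(C)[Si](C)(C)Cl
Why: Imidazole-promoted silylation of a phenol in DMF is standard even for chelated hydroxyls, and the mask is needed because a free, para-unsubstituted phenol would be attacked by the hypervalent iodine oxidant of step 4.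

**Step 3**
Reactants: 5 5-[(tert-butyldimethylsilyl)oxy]-7-methoxy-2,2-dimethyl-2H-chromene-6-carbaldehyde
Product: 6 (E)-5-[(tert-butyldimethylsilyl)oxy]-7-methoxy-2,2-dimethyl-2H-chromene-6-carbaldehyde oxime
Conditions: NH2OH·HCl (1.5 equiv), pyridine (3 equiv), EtOH, 25 °C
Reagents that add atoms: hydroxylamine hydrochloride, NO.Cl
Why: Oxime formation by condensation of an aldehyde with hydroxylamine is general, and the pyridine-buffered medium should leave the aryl silyl ether and the chromene alkene untouched.

**Step 4**
Reactants: 6 (E)-5-[(tert-butyldimethylsilyl)oxy]-7-methoxy-2,2-dimethyl-2H-chromene-6-carbaldehyde oxime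
Product: 7 5-[(tert-butyldimethylsilyl)oxy]-7-methoxy-2,2-dimethyl-2H-chromene-6-carbonitrile oxide
Conditions: PhI(OAc)2 (1.05 equiv), TFA (5 mol %), MeOH, 0 °C
Reagents that add atoms: none
Why: Oxidative dehydrogenation of an aldoxime by the trivalent iodine reagent (ligand exchange at iodine, then loss of iodobenzene and acetic acid) is an established nitrile oxide synthesis, and the silyloxy and methoxy groups on both sides of the dipole should make 7 isolable like other 2,6-disubstituted benzonitrile oxides.

**Step 5**
Reactants: 7 5-[(tert-butyldimethylsilyl)oxy]-7-methoxy-2,2-dimethyl-2H-chromene-6-carbonitrile oxide; 8 styrene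
Product: 9 rac-3-{5-[(tert-butyldimethylsilyl)oxy]-7-methoxy-2,2-dimethyl-2H-chromen-6-yl}-5-phenyl-4,5-dihydroisoxazole
Conditions: excess styrene, BHT (cat.), toluene, 70 °C
Reagents that add atoms: none
Why: The nitrile oxide, a propargyl-type 1,3-dipole, and styrene should combine in a concerted, asynchronous, suprafacial [3+2] (Huisgen) cycloaddition in which the dipole carbon bonds to the terminal CH2 and the dipole oxygen to the benzylic carbon. The closest known reaction type is the thermal addition of isolable 2,6-disubstituted benzonitrile oxides (mesityl, 2,4,6-trimethoxyphenyl) to styrene, which gives 3-aryl-5-phenyl-4,5-dihydroisoxazoles. The five-membered ring is closed by the cycloaddition itself, C3–C4 and O1–C5 forming in one transition state, so no separate cyclisation mode has to be met. The new stereocentre C5 is under no control because neither partner is chiral, so 9 should form as a racemate, from which step 6 takes the (S)-enantiomer. The step needs regioselectivity for the 5-phenyl isomer, which follows from the large LUMO coefficient at the dipole carbon meeting the large HOMO coefficient at the unsubstituted alkene terminus and from sterics. It also needs chemoselectivity for styrene over the cis-disubstituted, ring-fused chromene alkene, which the lower steric demand and the excess of styrene should secure, while the two flanking oxygen substituents hold back furoxan formation.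

**Step 6**
Reactants: 9 rac-3-{5-[(tert-butyldimethylsilyl)oxy]-7-methoxy-2,2-dimethyl-2H-chromen-6-yl}-5-phenyl-4,5-dihydroisoxazole
Product: 10 (S)-3-{5-[(tert-butyldimethylsilyl)oxy]-7-methoxy-2,2-dimethyl-2H-chromen-6-yl}-5-phenyl-4,5-dihydroisoxazole
Conditions: preparative HPLC, cellulose tris(3,5-dimethylphenylcarbamate) on silica, hexane/i-PrOH, 25 °C
Reagents that add atoms: none
Why: Resolution by chromatography on a chiral stationary phase is routine for neutral, UV-active 3,5-diaryl-4,5-dihydroisoxazoles, and C5 carries neither an acidic hydrogen nor a leaving group, so the collected (S)-enantiomer should be configurationally stable; the stereocentre is selected here, not created.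

**Step 7**
Reactants: 10 (S)-3-{5-[(tert-butyldimethylsilyl)oxy]-7-methoxy-2,2-dimethyl-2H-chromen-6-yl}-5-phenyl-4,5-dihydroisoxazole
Product: 12 (S)-1-{5-[(tert-butyldimethylsilyl)oxy]-7-methoxy-2,2-dimethyl-2H-chromen-6-yl}-3-hydroxy-3-phenylpropan-1-one, via hydroxy ketimine 11 (not isolated)
Conditions: Mo(CO)6 (1 equiv), MeCN/H2O (15:1), 80 °C; then 5% aq. citric acid, THF, 25 °C
Reagents that add atoms: water, O
Why: Reductive N–O cleavage of 4,5-dihydroisoxazoles by zerovalent molybdenum carbonyl in wet acetonitrile, followed by hydrolysis of the N–H ketimine, is an established unmasking of beta-hydroxy ketones that spares alkenes and aryl silyl ethers and touches no bond at the carbinol carbon, so the (S)-configuration is carried over.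

**Step 8**
Reactants: 12 (S)-1-{5-[(tert-butyldimethylsilyl)oxy]-7-methoxy-2,2-dimethyl-2H-chromen-6-yl}-3-hydroxy-3-phenylpropan-1-one
Product: 13 (S)-3-hydroxy-1-(5-hydroxy-7-methoxy-2,2-dimethyl-2H-chromen-6-yl)-3-phenylpropan-1-one
Conditions: TBAF (1.1 equiv), AcOH (1.5 equiv), THF, 0 °C
Reagents that add atoms: none
Why: Fluoride-mediated desilylation of an aryl silyl ether is fast at 0 °C, and buffering with acetic acid should keep the medium from triggering retro-aldol cleavage or dehydration of the beta-hydroxy ketone, whose freed phenol then hydrogen-bonds to the ketone.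

**Compound list**

1 | 2,4-dihydroxy-6-methoxybenzaldehyde | COc1cc(O)cc(O)c1C=O | starting material
2 | 3-methylbut-2-enal | CC(C)=CC=O | starting material
3 | 2-hydroxy-6-methoxy-3-(3-methylbut-2-en-1-ylidene)-4-oxocyclohexa-1,5-diene-1-carbaldehyde (quinone methide) | O=CC1=C(O)C(=CC=C(C)C)C(=O)C=C1OC | intermediate (not isolated)
4 | 5-hydroxy-7-methoxy-2,2-dimethyl-2H-chromene-6-carbaldehyde | COc1cc2c(c(O)c1C=O)C=CC(C)(C)O2 | intermediate
5 | 5-[(tert-butyldimethylsilyl)oxy]-7-methoxy-2,2-dimethyl-2H-chromene-6-carbaldehyde | COc1cc2c(c(O[Si](C)(C)C(C)(C)C)c1C=O)C=CC(C)(C)O2 | intermediate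
6 | (E)-5-[(tert-butyldimethylsilyl)oxy]-7-methoxy-2,2-dimethyl-2H-chromene-6-carbaldehyde oxime | COc1cc2c(c(O[Si](C)(C)C(C)(C)C)c1/C=N/O)C=CC(C)(C)O2 | intermediate
7 | 5-[(tert-butyldimethylsilyl)oxy]-7-methoxy-2,2-dimethyl-2H-chromene-6-carbonitrile oxide | COc1cc2c(c(O[Si](C)(C)C(C)(C)C)c1C#[N+][O-])C=CC(C)(C)O2 | intermediate
8 | styrene | C=Cc1ccccc1 | starting material
9 | rac-3-{5-[(tert-butyldimethylsilyl)oxy]-7-methoxy-2,2-dimethyl-2H-chromen-6-yl}-5-phenyl-4,5-dihydroisoxazole | COc1cc2c(c(O[Si](C)(C)C(C)(C)C)c1C3=NOC(c4ccccc4)C3)C=CC(C)(C)O2 | intermediate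
10 | (S)-3-{5-[(tert-butyldimethylsilyl)oxy]-7-methoxy-2,2-dimethyl-2H-chromen-6-yl}-5-phenyl-4,5-dihydroisoxazole | COc1cc2c(c(O[Si](C)(C)C(C)(C)C)c1C3=NO[C@H](c4ccccc4)C3)C=CC(C)(C)O2 | intermediate
11 | (S)-3-{5-[(tert-butyldimethylsilyl)oxy]-7-methoxy-2,2-dimethyl-2H-chromen-6-yl}-3-imino-1-phenylpropan-1-ol | COc1cc2c(c(O[Si](C)(C)C(C)(C)C)c1C(=N)C[C@H](O)c1ccccc1)C=CC(C)(C)O2 | intermediate (not isolated)
12 | (S)-1-{5-[(tert-butyldimethylsilyl)oxy]-7-methoxy-2,2-dimethyl-2H-chromen-6-yl}-3-hydroxy-3-phenylpropan-1-one | COc1cc2c(c(O[Si](C)(C)C(C)(C)C)c1C(=O)C[C@H](O)c1ccccc1)C=CC(C)(C)O2 | intermediate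
13 | (S)-3-hydroxy-1-(5-hydroxy-7-methoxy-2,2-dimethyl-2H-chromen-6-yl)-3-phenylpropan-1-one | COc1cc2c(c(O)c1C(=O)C[C@H](O)c1ccccc1)C=CC(C)(C)O2 | target

**Step count**

Total: 8 steps, the resolution counted as one. Longest linear sequence: 8 steps, from 1 to 13.

**Steps most likely to fail**

1. Step 7. The ring opening of the doubly ortho-flanked isoxazoline may be slow, and prolonged heating may then cause loss of water from the beta-hydroxy ketimine or retro-aldol cleavage. The shielded ketimine may also hydrolyse sluggishly. The fallback sets out from 10 and reverses the order of unmasking. The silyl group is removed first (TBAF, AcOH, THF, 0 °C) to give (S)-7-methoxy-2,2-dimethyl-6-(5-phenyl-4,5-dihydroisoxazol-3-yl)-2H-chromen-5-ol F1, which no longer carries a bulky ortho group. The N–O bond of F1 is then cleaved by single-electron reduction with SmI2 (THF, 0 °C) to the hydrogen-bonded (S)-6-(3-hydroxy-1-imino-3-phenylpropyl)-7-methoxy-2,2-dimethyl-2H-chromen-5-ol F2. Aqueous B(OH)3 hydrolyses F2 in the same flask, and the sequence comes back to the route at 13.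

2. Step 1. Regiocontrol in the carbon–carbon bond-forming condensation may be incomplete, with attack at C5 next to the methoxy group, and the enal may self-condense. The fallback sets out from 1 and builds the pyran ring by a sigmatropic route. The non-chelated 4-hydroxyl is alkylated with 3-chloro-3-methylbut-1-yne (K2CO3, KI, CuI cat., acetone, reflux) to give 2-hydroxy-6-methoxy-4-[(2-methylbut-3-yn-2-yl)oxy]benzaldehyde F3. Heating F3 in N,N-diethylaniline at about 190 °C should bring about aryl propargyl ether Claisen rearrangement toward the chelated side, a 1,5-hydrogen shift and oxa-6π-electrocyclisation. The sequence comes back to the route at 4.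

3. Step 6. The two enantiomers may separate incompletely on the preparative phase, or the throughput may be too low. The fallback sets out from 9 and moves the resolution to the alcohol stage. Racemic 9 is opened under the conditions of step 7, via the racemic 3-{5-[(tert-butyldimethylsilyl)oxy]-7-methoxy-2,2-dimethyl-2H-chromen-6-yl}-3-imino-1-phenylpropan-1-ol F4, to the racemic 1-{5-[(tert-butyldimethylsilyl)oxy]-7-methoxy-2,2-dimethyl-2H-chromen-6-yl}-3-hydroxy-3-phenylpropan-1-one F5. F5 is then subjected to lipase-catalysed kinetic resolution (Burkholderia cepacia lipase, vinyl acetate, t-BuOMe, 35 °C). By the empirical size rule for lipase acylation of secondary aryl carbinols, with the phenyl ring as the large group and the CH2 chain as the medium one, the (R)-alcohol is expected to be converted into (R)-3-{5-[(tert-butyldimethylsilyl)oxy]-7-methoxy-2,2-dimethyl-2H-chromen-6-yl}-3-oxo-1-phenylpropyl acetate F6. The unreacted (S)-alcohol is separated from F6 on silica, and the sequence comes back to the route at 12.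

**Further compounds**

F1 | step 7 | (S)-7-methoxy-2,2-dimethyl-6-(5-phenyl-4,5-dihydroisoxazol-3-yl)-2H-chromen-5-ol | COc1cc2c(c(O)c1C3=NO[C@H](c4ccccc4)C3)C=CC(C)(C)O2
F2 | step 7 | (S)-6-(3-hydroxy-1-imino-3-phenylpropyl)-7-methoxy-2,2-dimethyl-2H-chromen-5-ol | COc1cc2c(c(O)c1C(=N)C[C@H](O)c1ccccc1)C=CC(C)(C)O2
F3 | step 1 | 2-hydroxy-6-methoxy-4-[(2-methylbut-3-yn-2-yl)oxy]benzaldehyde | COc1cc(OC(C)(C)C#C)cc(O)c1C=O
F4 | step 6 | rac-3-{5-[(tert-butyldimethylsilyl)oxy]-7-methoxy-2,2-dimethyl-2H-chromen-6-yl}-3-imino-1-phenylpropan-1-ol | COc1cc2c(c(O[Si](C)(C)C(C)(C)C)c1C(=N)CC(O)c1ccccc1)C=CC(C)(C)O2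
F5 | step 6 | rac-1-{5-[(tert-butyldimethylsilyl)oxy]-7-methoxy-2,2-dimethyl-2H-chromen-6-yl}-3-hydroxy-3-phenylpropan-1-one | COc1cc2c(c(O[Si](C)(C)C(C)(C)C)c1C(=O)CC(O)c1ccccc1)C=CC(C)(C)O2
F6 | step 6 | (R)-3-{5-[(tert-butyldimethylsilyl)oxy]-7-methoxy-2,2-dimethyl-2H-chromen-6-yl}-3-oxo-1-phenylpropyl acetate | COc1cc2c(c(O[Si](C)(C)C(C)(C)C)c1C(=O)C[C@@H](OC(C)=O)c1ccccc1)C=CC(C)(C)O2
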